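## Retrosynthetic overview
1. The last bond made is the tertiary C–OH bond, with oxygen from water. It ends a photocatalytic cascade that starts at a C3–Cl bond of a 7-endo type A bicyclo[3.3.1]nonane-2,4,9-trione and closes ring C (C3–C11) and ring D (C12–C13) on the way.
2. Ring B (C1–C8 bond) comes from an intramolecular SN1 alkylation of the benzoyl-bearing carbon by a tertiary chloride. C3 is already quaternary (Cl, prenyl), so only the type A mode is open.
3. Ring A is bought as an arene. 3-Chloro-5-geranylphlorobenzophenone is dearomatised at C5 by a chiral primary triflate, then quaternised at C3 by prenyl bromide. The chlorine blocks C3, steers both alkylations and later serves as the radical trigger.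
4. Absolute configuration comes from (S)-lavandulol, obtained by enantioselective lipase O-acylation of the cheap racemate. C7 relays to C5 and C1 (with one separation), then to C3, C11 and C13 (cage control).
5. Ring order: A (aromatic) → B → C → D.

**Notation.** C1 is the benzoyl-bearing bridgehead, C2 and C4 the ring carbonyls, and C3 the carbon between them. C5 is the geranyl-bearing bridgehead, C6 is CH2, C7 is CH, C8 is CMe2 and C9 is the bridging C=O. C10 is the CH2 on C7, C11 is CH, C12 is CMe2, C13 is the CH bearing the hydroxyisopropyl group, and C14 is the CH2 on C3.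
- Ring A = C1-C2-C3-C4-C5-C9
- Ring B = C1-C9-C5-C6-C7-C8
- Ring C = C3-C4-C5-C6-C7-C10-C11
- Ring D = C3-C11-C12-C13-C14

**Assumption.** Immobilised Candida antarctica lipase B acetylates (R)-lavandulol faster than (S)-lavandulol (moderate E), so the (S)-alcohol is harvested at about 70 % conversion.

## Route

Step 1
Reactants: 1 2,4,6-trihydroxybenzophenone; 2 geranyl bromide
Product: 3 3-geranyl-2,4,6-trihydroxybenzophenone
Conditions: 2 (0.9 equiv), 10 % aq KOH, 0 °C to rt
Reagents that add atoms: none
Why: Base-mediated C-alkylation of a phloroglucinolate by an allylic bromide (SN2) goes to one of the two equivalent free ring carbons, the bromide as limiting reagent holds back a second alkylation, no stereocentre forms and the E alkene is kept.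

Step 2
Reactants: 3 3-geranyl-2,4,6-trihydroxybenzophenone
Product: 4 3-chloro-5-geranyl-2,4,6-trihydroxybenzophenone
Conditions: NCS (1.0 equiv), MeCN, −20 to 0 °C, dark
Reagents that add atoms: N-chlorosuccinimide, O=C1CCC(=O)N1Cl
Why: Electrophilic aromatic chlorination hits the only free, strongly activated ring carbon far faster than NCS touches trisubstituted alkenes, and it installs the atom that later blocks C3, directs the alkylations and triggers the radical cascade.

Step 3
Reactants: 5 (±)-lavandulol
Product: 6 (S)-lavandulol
Conditions: immobilised Candida antarctica lipase B, vinyl acetate (1.0 equiv), MTBE, 30 °C, stopped at ca. 70 % conversion, chromatography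
Reagents that add atoms: none
Why: Lipase-catalysed kinetic resolution by enantioselective O-acylation removes the (R)-alcohol as its acetate and leaves the (S)-alcohol in at least 97 % ee, which fixes C7 and through it the absolute configuration of the whole target.

Step 4
Reactants: 6 (S)-lavandulol
Product: 7 (R)-2-(2-chloropropan-2-yl)-5-methylhex-4-en-1-ol
Conditions: Co(BF4)2·6H2O (5 mol%), SALDIPAC ligand (5 mol%), t-BuOOH (0.3 equiv), PhSiH3 (1.2 equiv), TsCl (1.5 equiv), EtOH, 23 °C
Reagents that add atoms: p-toluenesulfonyl chloride, Cc1ccc(cc1)S(=O)(=O)Cl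
Why: Cobalt-hydride hydrogen-atom-transfer Markovnikov hydrochlorination engages the 1,1-disubstituted alkene much faster than the trisubstituted one, the tertiary radical takes chlorine from TsCl, and the neighbouring stereocentre is untouched (the descriptor changes only through priorities).

Step 5
Reactants: 7 (R)-2-(2-chloropropan-2-yl)-5-methylhex-4-en-1-ol
Product: 8 (R)-2-(2-chloropropan-2-yl)-5-methylhex-4-enyl trifluoromethanesulfonate
Conditions: Tf2O (1.1 equiv), 2,6-lutidine (1.3 equiv), CH2Cl2, −78 °C, cold aqueous wash, used at once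
Reagents that add atoms: trifluoromethanesulfonic anhydride, O=S(=O)(OS(=O)(=O)C(F)(F)F)C(F)(F)F
Why: Standard O-sulfonylation of a primary alcohol at low temperature gives the only leaving group reactive enough for C-alkylation by a β-branched unactivated carbon, and the tertiary chloride and the alkene are inert under these conditions.

Step 6
Reactants: 4 3-chloro-5-geranyl-2,4,6-trihydroxybenzophenone; 8 (R)-2-(2-chloropropan-2-yl)-5-methylhex-4-enyl trifluoromethanesulfonate; 9 prenyl bromide
Product: 11 (6S)-4-benzoyl-2-chloro-6-[(2R)-2-(2-chloropropan-2-yl)-5-methylhex-4-enyl]-6-geranyl-5-hydroxy-2-prenylcyclohex-4-ene-1,3-dione (C2 epimers), via mono-alkylated chlorodienone 10 (not isolated)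
Conditions: 4, LiHMDS (3.05 equiv), THF, −78 to 0 °C; 8 (1.1 equiv), 0 °C; then 9 (1.2 equiv), 0 °C to rt; 1 M HCl
Reagents that add atoms: none
Why: Alkylative dearomatisation (SN2 C-alkylation of the trilithium phloroglucinolate) occurs at the geranyl-bearing carbon because the chloro-bearing carbon is inductively deactivated and the benzoyl-bearing carbon is the least nucleophilic, the remaining dianion is then C-prenylated at the chloro-bearing carbon, C5 forms without facial control (about 1:1, the unwanted epimer is removed after step 7), and both epimers at the chloro-bearing carbon are used because that centre is planarised in step 8.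

Step 7
Reactants: 11 (6S)-4-benzoyl-2-chloro-6-[(2R)-2-(2-chloropropan-2-yl)-5-methylhex-4-enyl]-6-geranyl-5-hydroxy-2-prenylcyclohex-4-ene-1,3-dione
Product: 13 (1S,5S,7R)-1-benzoyl-3-chloro-5-geranyl-8,8-dimethyl-3,7-diprenylbicyclo[3.3.1]nonane-2,4,9-trione (7-endo; C3 epimers), via trimethylsilyl enol ether 12 (not isolated)
Conditions: BSA (2.0 equiv), CH2Cl2, rt; then AgOTf (1.1 equiv), −78 to −20 °C; aq NaHCO3; chromatography (removes the 7-exo isomer from the C5 epimer)
Reagents that add atoms: none
Why: Intramolecular Reetz-type α-tert-alkylation of a silyl enol ether (silver-promoted SN1) ionises only the tertiary C–Cl bond, no Brønsted acid is present to protonate geranyl or prenyl groups, quaternary C3 leaves C1 as the only carbon nucleophile, O-alkylation is reversible under the TMSOTf formed, and C1 is set by the tether (the new bond must be cis to C5–C6), which for this C5/C7 pair places the C7 prenyl group endo.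

Step 8
Reactants: 13 (1S,5S,7R)-1-benzoyl-3-chloro-5-geranyl-8,8-dimethyl-3,7-diprenylbicyclo[3.3.1]nonane-2,4,9-trione
Product: 15 target CNP0164095.1 (1S,3S,5R,7R,11S,13R), via cage tertiary chloride 14 (not isolated)
Conditions: fac-Ir(ppy)3 (1 mol%), 2,6-lutidine (1.5 equiv), 1,1,1,3,3,3-hexafluoropropan-2-ol/H2O 9:1 (0.02 M), argon, 450 nm LEDs, 25 °C
Reagents that add atoms: water, O
Why: Proposed new method: a redox-neutral photocatalytic transannular radical–polar crossover hydroxy-bicyclisation of a tertiary 2-chloro-1,3-diketone, in which excited fac-Ir(ppy)3 reduces the weak C3–Cl bond of either C3 epimer to chloride and a planar electrophilic C3 radical, this radical can bond only on its endo face (C3 becomes S) and adds to C11 of the endo C7 prenyl group held above it (ring C; the equatorial bridgehead geranyl group cannot reach C3), the CMe2 terminus turns to the C6 methylene side away from the C8 methyl groups so that C11 is S, the tertiary C12 radical closes 5-exo-trig onto C13 of the C3 prenyl group, placing the new radical centre on the convex face so that C13 is R (ring D), and the terminal tertiary radical is either oxidised by the tetravalent iridium species or takes chlorine from 13 to give 14, both paths ending in the same tertiary cation in this strongly ionising medium, where water forms the C–O bond; the closest known reaction types are photoredox atom-transfer radical addition and oxyalkylation of alkenes by α-halocarbonyl compounds in the presence of water and Mn(OAc)3-mediated radical cascades of dearomatised acylphloroglucinols, neither shown for a transannular closure on a bridged 3-halo trione or for a hydroxyl-terminated cascade of this kind.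

## Compound list
1 | 2,4,6-trihydroxybenzophenone | O=C(c1ccccc1)c1c(O)cc(O)cc1O | starting material
2 | geranyl bromide, (E)-1-bromo-3,7-dimethylocta-2,6-diene | CC(C)=CCC/C(C)=C/CBr | starting material
3 | 3-geranyl-2,4,6-trihydroxybenzophenone | CC(C)=CCC/C(C)=C/Cc1c(O)cc(O)c(C(=O)c2ccccc2)c1O | intermediate
4 | 3-chloro-5-geranyl-2,4,6-trihydroxybenzophenone | CC(C)=CCC/C(C)=C/Cc1c(O)c(Cl)c(O)c(C(=O)c2ccccc2)c1O | intermediate
5 | (±)-lavandulol, 5-methyl-2-(prop-1-en-2-yl)hex-4-en-1-ol | CC(C)=CCC(CO)C(C)=C | starting material
6 | (S)-lavandulol | CC(C)=CC[C@H](CO)C(C)=C | intermediate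
7 | (R)-2-(2-chloropropan-2-yl)-5-methylhex-4-en-1-ol | CC(C)=CC[C@H](CO)C(C)(C)Cl | intermediate
8 | (R)-2-(2-chloropropan-2-yl)-5-methylhex-4-enyl trifluoromethanesulfonate | CC(C)=CC[C@H](COS(=O)(=O)C(F)(F)F)C(C)(C)Cl | intermediate
9 | prenyl bromide, 1-bromo-3-methylbut-2-ene | CC(C)=CCBr | starting material
10 | (6S)-4-benzoyl-2-chloro-6-[(2R)-2-(2-chloropropan-2-yl)-5-methylhex-4-enyl]-6-geranyl-3,5-dihydroxycyclohexa-2,4-dien-1-one (present as dilithium salt; productive epimer drawn, formed together with its 6R epimer) | CC(C)=CCC/C(C)=C/C[C@@]1(C[C@@H](CC=C(C)C)C(C)(C)Cl)C(=O)C(Cl)=C(O)C(C(=O)c2ccccc2)=C1O | intermediate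
11 | (6S)-4-benzoyl-2-chloro-6-[(2R)-2-(2-chloropropan-2-yl)-5-methylhex-4-enyl]-6-geranyl-5-hydroxy-2-prenylcyclohex-4-ene-1,3-dione (both C2 epimers; productive 6S epimer drawn) | CC(C)=CCC/C(C)=C/C[C@@]1(C[C@@H](CC=C(C)C)C(C)(C)Cl)C(=O)C(Cl)(CC=C(C)C)C(=O)C(C(=O)c2ccccc2)=C1O | intermediate
12 | 5-O-trimethylsilyl enol ether of 11 | CC(C)=CCC/C(C)=C/C[C@@]1(C[C@@H](CC=C(C)C)C(C)(C)Cl)C(=O)C(Cl)(CC=C(C)C)C(=O)C(C(=O)c2ccccc2)=C1O[Si](C)(C)C | intermediate
13 | (1S,5S,7R)-1-benzoyl-3-chloro-5-geranyl-8,8-dimethyl-3,7-diprenylbicyclo[3.3.1]nonane-2,4,9-trione (C7 prenyl endo, syn to the C2–C4 bridge; both C3 epimers) | CC(C)=CCC/C(C)=C/C[C@@]12C[C@@H](CC=C(C)C)C(C)(C)[C@](C(=O)c3ccccc3)(C2=O)C(=O)C(Cl)(CC=C(C)C)C1=O | intermediate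
14 | cage tertiary chloride: the target skeleton with 13-(2-chloropropan-2-yl) in place of 13-(2-hydroxypropan-2-yl) (1S,3S,5R,7R,11S,13R) | CC(C)=CCC/C(C)=C/C[C@@]12C[C@H]3C[C@H]4C(C)(C)[C@H](C(C)(C)Cl)C[C@]4(C1=O)C(=O)[C@@](C(=O)c1ccccc1)(C2=O)C3(C)C | intermediate
15 | CNP0164095.1: homoadamantane-type caged acylphloroglucinol, 1-benzoyl, 5-geranyl, 8,8- and 12,12-dimethyl, 13-(2-hydroxypropan-2-yl), C3–C11 and C12–C13 closed (1S,3S,5R,7R,11S,13R) | CC(C)=CCC/C(C)=C/C[C@@]12C[C@H]3C[C@H]4C(C)(C)[C@H](C(C)(C)O)C[C@]4(C1=O)C(=O)[C@@](C(=O)c1ccccc1)(C2=O)C3(C)C | target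

## Step count and risks
- Total step count: 8.
- Longest linear sequence: 6 (steps 3, 4, 5, 6, 7, 8, from 5).

**Step 6.**
- Risk: a quaternary carbon must be made using a hindered, unactivated triflate. O-alkylation and attack at the chloro-bearing carbon compete, and there is no facial control at C5.
- Fallback: it sets out from 1 and comes back at 11, and it inverts the order of bond formation at C5.
  - Compound 1 is chlorinated with NCS to 3-chloro-2,4,6-trihydroxybenzophenone F1.
  - The only free ring carbon of this compound is alkylated by 8 (LiHMDS, THF). The product rearomatises, so the hindered electrophile does not have to build a quaternary centre. This gives 3-chloro-5-[(2R)-2-(2-chloropropan-2-yl)-5-methylhex-4-enyl]-2,4,6-trihydroxybenzophenone F2.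
  - The quaternary C5 is then created using the much more reactive allylic bromide 2 (lupulone-type dearomatisation), which gives 10.
  - Bromide 9 is added in the same flask to reach 11.

**Step 7.**
- Risk: the ring closure joins two fully substituted carbons and must place the C7 prenyl group endo. E1 loss of a proton from the cation is an irreversible side path.
- Fallback: it sets out from 11 and comes back at 13, and it closes the ring through oxygen first.
  - Unsilylated 11 is ionised with Ag2CO3 in CH2Cl2, and the cation is caught by the neighbouring enol oxygen in a fast, unstrained closure. This gives the O-cyclised 2,2-dimethyl-3-prenyl pyran-fused enone F3, which is isolated.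
  - Catalytic TMSOTf in CH2Cl2 at −40 °C re-ionises the tertiary enol ether, and the ion pair collapses at C1 (1,3 O-to-C shift) to 13.

**Step 8** (the proposed new step).
- Risk: the C3 radical may be reduced to the enolate before it cyclises, the first closure may be slow, and the final cation may lose a proton instead of taking up water.
- Fallback by known chemistry: it sets out from 13 and comes back at 15.
  - Zn in AcOH removes the chlorine and gives the enolic 7-endo type A trione F4.
  - Mn(OAc)3·2H2O (2.2 equiv) and Cu(OAc)2 (1 equiv) in AcOH at rt run the oxidative radical bicyclisation. The terminal radical is oxidised to the alkene, giving the 13-isopropenyl cage F5.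
  - A Mukaiyama hydration (Co(acac)2, PhSiH3, O2, i-PrOH, then PPh3) converts only the 1,1-disubstituted alkene, not the trisubstituted geranyl alkenes, into the tertiary alcohol 15.

Further compounds
F1 | step 6 | 3-chloro-2,4,6-trihydroxybenzophenone | O=C(c1ccccc1)c1c(O)cc(O)c(Cl)c1O
F2 | step 6 | 3-chloro-5-[(2R)-2-(2-chloropropan-2-yl)-5-methylhex-4-enyl]-2,4,6-trihydroxybenzophenone | CC(C)=CC[C@H](Cc1c(O)c(Cl)c(O)c(C(=O)c2ccccc2)c1O)C(C)(C)Cl
F3 | step 7 | O-cyclised isomer of 13: 2,2-dimethyl-3-prenyl pyran ring closed from the enol oxygen next to C5 onto C8, C5 and C7 configured as in 11 | CC(C)=CCC/C(C)=C/C[C@]12C[C@@H](CC=C(C)C)C(C)(C)OC1=C(C(=O)c3ccccc3)C(=O)C(Cl)(CC=C(C)C)C2=O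
F4 | step 8 | 1-benzoyl-5-geranyl-4-hydroxy-8,8-dimethyl-3,7-diprenylbicyclo[3.3.1]non-3-ene-2,9-dione, 7-endo, C1, C5 and C7 configured as in 13 | CC(C)=CCC/C(C)=C/C[C@@]12C[C@@H](CC=C(C)C)C(C)(C)[C@](C(=O)c3ccccc3)(C2=O)C(=O)C(CC=C(C)C)=C1O
F5 | step 8 | 13-isopropenyl cage, all stereocentres as in 15 | CC(C)=CCC/C(C)=C/C[C@@]12C[C@H]3C[C@H]4C(C)(C)[C@H](C(C)=C)C[C@]4(C1=O)C(=O)[C@@](C(=O)c1ccccc1)(C2=O)C3(C)C
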